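**Retrosynthetic overview** (side-chain carbons are C1′, on the ring, to C32′)
1. Target 20 ⇐ dimethyl ether 19 by oxidative demethylation, which forms both quinone C=O bonds last. No ring is built: the naphthalene core comes intact from menadione.
2. 19 ⇐ head-to-tail allyl–allyl coupling (C20′–C21′) of allylic bromide 16 with farnesylbarium; 16 ⇐ copper-catalysed C8′–C9′ coupling of the chiral Grignard from bromide 10 with hydroxy acetate 12.
3. Key step: site-selective allylic C–H hydroxylation (C–O bond at the terminal E-methyl group), used on geranyl arene 7 (→ 8) and on farnesyl acetate (→ 12). The new C8′–O bond first directs the hydrogenation and then serves as the leaving group.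
4. The 7′R centre ⇐ hydroxyl-directed enantioselective hydrogenation of diene alcohol 8 (proposed new step).
5. 7 ⇐ aryl Grignard of bromide 4 + geranyl bromide; 4 ⇐ menadione in two steps.

Assumption: the SMILES is read as the 7′R isomer of 6′,7′-dihydromenaquinone-8 (second isoprene unit saturated, six E olefins); geranyl bromide, (2E,6E)-farnesyl acetate and (2E,6E)-farnesyl chloride are taken as catalogue materials.

**Step 1**
Reactants: 1 menadione (2-methylnaphthalene-1,4-dione)
Product: 3 1,4-dimethoxy-2-methylnaphthalene, via menadiol 2 (not isolated)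
Conditions: Na2S2O4, Bu4NBr (cat.), THF/H2O, 25 °C; then KOH (aq), Me2SO4, 25 °C
Reagents that add atoms: dimethyl sulfate, COS(=O)(=O)OC
Why: Na2S2O4 reduces the quinone to menadiol, whose bis-phenoxide is O-methylated in the same pot (reductive methylation, Williamson ether synthesis); no stereocentre is involved.

**Step 2**
Reactants: 3 1,4-dimethoxy-2-methylnaphthalene
Product: 4 2-bromo-1,4-dimethoxy-3-methylnaphthalene
Conditions: Br2, CH2Cl2, 0 °C
Reagents that add atoms: bromine, BrBr
Why: Electrophilic aromatic bromination goes to C3, the only free position of the doubly methoxy-activated ring.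

**Step 3**
Reactants: 4 2-bromo-1,4-dimethoxy-3-methylnaphthalene, 5 geranyl bromide [(2E)-1-bromo-3,7-dimethylocta-2,6-diene]
Product: 7 2-[(2E)-3,7-dimethylocta-2,6-dien-1-yl]-1,4-dimethoxy-3-methylnaphthalene, via aryl Grignard 6 (not isolated)
Conditions: Mg, THF, 45 °C; then 5, THF, 0 → 25 °C
Reagents that add atoms: none
Why: Grignard allylation, in which the aryl Grignard displaces the primary allylic bromide at the alpha carbon (SN2) with retention of the E olefin, as established for menaquinone dimethyl ethers.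

**Step 4**
Reactants: 7 2-[(2E)-3,7-dimethylocta-2,6-dien-1-yl]-1,4-dimethoxy-3-methylnaphthalene
Product: 8 (2E,6E)-8-(1,4-dimethoxy-3-methylnaphthalen-2-yl)-2,6-dimethylocta-2,6-dien-1-ol
Conditions: SeO2 (0.3 equiv), t-BuOOH (3 equiv), salicylic acid (0.1 equiv), CH2Cl2, 0 → 25 °C
Reagents that add atoms: tert-butyl hydroperoxide, CC(C)(C)OO (terminal oxygen source); selenium dioxide, O=[Se]=O (oxygen-transfer catalyst)
Why: Catalytic SeO2 allylic oxidation (ene reaction, then [2,3]-sigmatropic shift) hydroxylates the E-methyl group of the terminal gem-dimethyl olefin, the most electron-rich and least hindered one, giving the E allylic alcohol whose C8′–O bond steers step 5 and is the handle for steps 6 and 8.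

**Step 5**
Reactants: 8 (2E,6E)-8-(1,4-dimethoxy-3-methylnaphthalen-2-yl)-2,6-dimethylocta-2,6-dien-1-ol
Product: 9 (2R,6E)-8-(1,4-dimethoxy-3-methylnaphthalen-2-yl)-2,6-dimethyloct-6-en-1-ol
Conditions: Ru(OAc)2[(R)-DTBM-SEGPHOS] (1 mol %), H2 (60 bar), MeOH, 25 °C
Reagents that add atoms: none
Why: Proposed new method: a divalent-ruthenium bisphosphine dicarboxylate exchanges acetate for the C8′ alkoxide, so only the adjacent C6′=C7′ olefin can chelate and insert into Ru–H through a five-membered oxaruthenacycle (hydride to C7′, Ru to C6′, then hydrogenolysis), while the remote C2′=C3′ olefin cannot chelate and stays untouched; the bulky 3,5-di-tert-butyl-4-methoxyphenyl groups of the (R)-ligand differentiate the faces of the E 2-methyl-2-alken-1-ol to give the 7′R centre (ligand hand taken by analogy with geraniol and tiglic acid, and inverted if the first run gives the S alcohol); the closest known reaction type is the Noyori–Takaya Ru–BINAP hydrogenation of 3,3-disubstituted allylic alcohols and of 2-methyl-2-alkenoic acids, which I believe has not been shown for a 2-methyl-2-alken-1-ol carrying a second trisubstituted olefin.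

**Step 6**
Reactants: 9 (2R,6E)-8-(1,4-dimethoxy-3-methylnaphthalen-2-yl)-2,6-dimethyloct-6-en-1-ol
Product: 10 2-[(2E,7R)-8-bromo-3,7-dimethyloct-2-en-1-yl]-1,4-dimethoxy-3-methylnaphthalene
Conditions: CBr4, PPh3, CH2Cl2, 0 °C
Reagents that add atoms: carbon tetrabromide, BrC(Br)(Br)Br
Why: Appel bromination replaces the primary hydroxyl by SN2 at C8′, one carbon away from the stereocentre, which is not touched.

**Step 7**
Reactants: 11 (2E,6E)-farnesyl acetate [(2E,6E)-3,7,11-trimethyldodeca-2,6,10-trien-1-yl acetate]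
Product: 12 (2E,6E,10E)-12-hydroxy-3,7,11-trimethyldodeca-2,6,10-trien-1-yl acetate
Conditions: SeO2 (0.3 equiv), t-BuOOH (3 equiv), salicylic acid (0.1 equiv), CH2Cl2, 0 → 25 °C
Reagents that add atoms: tert-butyl hydroperoxide, CC(C)(C)OO (terminal oxygen source); selenium dioxide, O=[Se]=O (oxygen-transfer catalyst)
Why: The same SeO2 allylic hydroxylation is selective for the terminal E-methyl group because the 2,3-olefin is deactivated by the allylic acetate, a known reaction of farnesyl acetate.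

**Step 8**
Reactants: 10 2-[(2E,7R)-8-bromo-3,7-dimethyloct-2-en-1-yl]-1,4-dimethoxy-3-methylnaphthalene, 12 (2E,6E,10E)-12-hydroxy-3,7,11-trimethyldodeca-2,6,10-trien-1-yl acetate
Product: 15 (2E,6E,10E,14R,18E)-20-(1,4-dimethoxy-3-methylnaphthalen-2-yl)-2,6,10,14,18-pentamethylicosa-2,6,10,18-tetraen-1-ol, via alkyl Grignard 13 (not isolated), via magnesium alkoxide 14 (not isolated)
Conditions: 10, Mg, THF, 45 °C; separately 12, t-BuMgCl (1.0 equiv), THF, −40 °C; combine, Li2CuCl4 (5 mol %), THF, −40 → 0 °C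
Reagents that add atoms: none
Why: Copper-catalysed Grignard cross-coupling with a primary allylic acetate (Kochi/Fouquet–Schlosser type) proceeds by alpha (SN2) substitution with retention of the E olefin, the hydroxyl of 12 being masked first as its magnesium alkoxide; the 7′R centre is beta to magnesium and is not affected.

**Step 9**
Reactants: 15 (2E,6E,10E,14R,18E)-20-(1,4-dimethoxy-3-methylnaphthalen-2-yl)-2,6,10,14,18-pentamethylicosa-2,6,10,18-tetraen-1-ol
Product: 16 2-[(2E,7R,10E,14E,18E)-20-bromo-3,7,11,15,19-pentamethylicosa-2,10,14,18-tetraen-1-yl]-1,4-dimethoxy-3-methylnaphthalene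
Conditions: PBr3 (0.4 equiv), pyridine (cat.), Et2O, −10 °C
Reagents that add atoms: phosphorus tribromide, BrP(Br)Br
Why: PBr3 converts the primary E allylic alcohol into the allylic bromide at low temperature without allylic transposition or loss of olefin geometry, the standard preparation of polyprenyl bromides.

**Step 10**
Reactants: 16 2-[(2E,7R,10E,14E,18E)-20-bromo-3,7,11,15,19-pentamethylicosa-2,10,14,18-tetraen-1-yl]-1,4-dimethoxy-3-methylnaphthalene, 17 (2E,6E)-farnesyl chloride [(2E,6E)-1-chloro-3,7,11-trimethyldodeca-2,6,10-triene]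
Product: 19 1,4-dimethoxy-2-methyl-3-[(2E,7R,10E,14E,18E,22E,26E)-3,7,11,15,19,23,27,31-octamethyldotriaconta-2,10,14,18,22,26,30-heptaen-1-yl]naphthalene, via farnesylbarium chloride 18 (not isolated)
Conditions: BaI2, Li biphenylide (LiC12H10, 2 equiv), THF, 25 °C; 17, −78 °C; then 16, −78 °C
Reagents that add atoms: none
Why: Yamamoto-type allylbarium cross-coupling, in which the allylic barium reagent made at −78 °C keeps its E geometry and attacks the allylic bromide alpha to alpha′, giving the head-to-tail 1,5-diene junction with both olefins intact.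

**Step 11**
Reactants: 19 1,4-dimethoxy-2-methyl-3-[(2E,7R,10E,14E,18E,22E,26E)-3,7,11,15,19,23,27,31-octamethyldotriaconta-2,10,14,18,22,26,30-heptaen-1-yl]naphthalene
Product: 20 2-methyl-3-[(2E,7R,10E,14E,18E,22E,26E)-3,7,11,15,19,23,27,31-octamethyldotriaconta-2,10,14,18,22,26,30-heptaen-1-yl]naphthalene-1,4-dione
Conditions: (NH4)2Ce(NO3)6 (2.5 equiv), MeCN/CH2Cl2/H2O, 0 °C
Reagents that add atoms: water, O
Why: Oxidative demethylation (two one-electron oxidations of the dimethoxynaphthalene, attack of water at the ipso carbons, loss of methanol) forms both quinone C=O bonds under conditions that leave isolated trisubstituted olefins and the stereocentre untouched.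

**Compound list**
1 | menadione (2-methylnaphthalene-1,4-dione) | CC1=CC(=O)c2ccccc2C1=O | starting material
2 | menadiol (2-methylnaphthalene-1,4-diol) | Cc1cc(O)c2ccccc2c1O | intermediate
3 | 1,4-dimethoxy-2-methylnaphthalene | COc1cc(C)c(OC)c2ccccc12 | intermediate
4 | 2-bromo-1,4-dimethoxy-3-methylnaphthalene | COc1c(Br)c(C)c(OC)c2ccccc12 | intermediate
5 | geranyl bromide, (2E)-1-bromo-3,7-dimethylocta-2,6-diene | CC(C)=CCC/C(C)=C/CBr | starting material
6 | (1,4-dimethoxy-3-methylnaphthalen-2-yl)magnesium bromide | COc1c([Mg]Br)c(C)c(OC)c2ccccc12 | intermediate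
7 | 2-[(2E)-3,7-dimethylocta-2,6-dien-1-yl]-1,4-dimethoxy-3-methylnaphthalene | CC(C)=CCC/C(C)=C/Cc1c(C)c(OC)c2ccccc2c1OC | intermediate
8 | (2E,6E)-8-(1,4-dimethoxy-3-methylnaphthalen-2-yl)-2,6-dimethylocta-2,6-dien-1-ol | OC/C(C)=C/CC/C(C)=C/Cc1c(C)c(OC)c2ccccc2c1OC | intermediate
9 | (2R,6E)-8-(1,4-dimethoxy-3-methylnaphthalen-2-yl)-2,6-dimethyloct-6-en-1-ol | OC[C@H](C)CCC/C(C)=C/Cc1c(C)c(OC)c2ccccc2c1OC | intermediate
10 | 2-[(2E,7R)-8-bromo-3,7-dimethyloct-2-en-1-yl]-1,4-dimethoxy-3-methylnaphthalene | BrC[C@H](C)CCC/C(C)=C/Cc1c(C)c(OC)c2ccccc2c1OC | intermediate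
11 | (2E,6E)-farnesyl acetate, (2E,6E)-3,7,11-trimethyldodeca-2,6,10-trien-1-yl acetate | CC(C)=CCC/C(C)=C/CC/C(C)=C/COC(C)=O | starting material
12 | (2E,6E,10E)-12-hydroxy-3,7,11-trimethyldodeca-2,6,10-trien-1-yl acetate | OC/C(C)=C/CC/C(C)=C/CC/C(C)=C/COC(C)=O | intermediate
13 | [(2R,6E)-8-(1,4-dimethoxy-3-methylnaphthalen-2-yl)-2,6-dimethyloct-6-en-1-yl]magnesium bromide | Br[Mg]C[C@H](C)CCC/C(C)=C/Cc1c(C)c(OC)c2ccccc2c1OC | intermediate
14 | chloromagnesium alkoxide of 12, (2E,6E,10E)-12-acetoxy-2,6,10-trimethyldodeca-2,6,10-trien-1-olate magnesium chloride | Cl[Mg]OC/C(C)=C/CC/C(C)=C/CC/C(C)=C/COC(C)=O | intermediate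
15 | (2E,6E,10E,14R,18E)-20-(1,4-dimethoxy-3-methylnaphthalen-2-yl)-2,6,10,14,18-pentamethylicosa-2,6,10,18-tetraen-1-ol | OC/C(C)=C/CC/C(C)=C/CC/C(C)=C/CC[C@H](C)CCC/C(C)=C/Cc1c(C)c(OC)c2ccccc2c1OC | intermediate
16 | 2-[(2E,7R,10E,14E,18E)-20-bromo-3,7,11,15,19-pentamethylicosa-2,10,14,18-tetraen-1-yl]-1,4-dimethoxy-3-methylnaphthalene | BrC/C(C)=C/CC/C(C)=C/CC/C(C)=C/CC[C@H](C)CCC/C(C)=C/Cc1c(C)c(OC)c2ccccc2c1OC | intermediate
17 | (2E,6E)-farnesyl chloride, (2E,6E)-1-chloro-3,7,11-trimethyldodeca-2,6,10-triene | CC(C)=CCC/C(C)=C/CC/C(C)=C/CCl | starting material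
18 | (2E,6E)-farnesylbarium chloride | CC(C)=CCC/C(C)=C/CC/C(C)=C/C[Ba]Cl | intermediate
19 | 1,4-dimethoxy-2-methyl-3-[(2E,7R,10E,14E,18E,22E,26E)-3,7,11,15,19,23,27,31-octamethyldotriaconta-2,10,14,18,22,26,30-heptaen-1-yl]naphthalene | CC(C)=CCC/C(C)=C/CC/C(C)=C/CC/C(C)=C/CC/C(C)=C/CC/C(C)=C/CC[C@H](C)CCC/C(C)=C/Cc1c(C)c(OC)c2ccccc2c1OC | intermediate
20 | 2-methyl-3-[(2E,7R,10E,14E,18E,22E,26E)-3,7,11,15,19,23,27,31-octamethyldotriaconta-2,10,14,18,22,26,30-heptaen-1-yl]naphthalene-1,4-dione (CNP0107344.1) | CC(C)=CCC/C(C)=C/CC/C(C)=C/CC/C(C)=C/CC/C(C)=C/CC/C(C)=C/CC[C@H](C)CCC/C(C)=C/CC1=C(C)C(=O)c2ccccc2C1=O | target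

**Step count and risks**
Total step count: 11. Longest linear sequence: 10 steps (steps 1–6 and 8–11, from menadione); step 7 is a one-step branch.

The three steps most likely to fail:

Step 5 (proposed new hydrogenation). The risks are low enantioselectivity for the 2-methyl-substituted allylic alcohol and ruthenium-hydride isomerisation of the allylic alcohol to the aldehyde. The fallback uses known chemistry, sets out from 8 and comes back at 9. Alcohol 8 is oxidised with MnO2 in CH2Cl2 to the enal (2E,6E)-8-(1,4-dimethoxy-3-methylnaphthalen-2-yl)-2,6-dimethylocta-2,6-dienal F1. F1 is oxidised with NaClO2, NaH2PO4 and 2-methyl-2-butene to (2E,6E)-8-(1,4-dimethoxy-3-methylnaphthalen-2-yl)-2,6-dimethylocta-2,6-dienoic acid F2. The established carboxylate-directed hydrogenation of 2-methyl-2-alkenoic acids, with Ru(OAc)2[(R)-H8-BINAP] and H2 in MeOH, then gives (2R,6E)-8-(1,4-dimethoxy-3-methylnaphthalen-2-yl)-2,6-dimethyloct-6-enoic acid F3. Reduction of F3 with LiAlH4 in THF returns 9.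

Step 8 (copper-catalysed coupling in the presence of the magnesium alkoxide). The risks are acetate attack or transfer, incomplete Grignard formation, and some SN2′ product. The fallback sets out from 10 and 11 and comes back at 15; it moves the C–O bond formation after the coupling. Grignard 13 (from 10) is coupled under the same Li2CuCl4 catalysis with plain farnesyl acetate 11, which has no free hydroxyl. This gives the polyene 2-[(2E,7R,10E,14E)-3,7,11,15,19-pentamethylicosa-2,10,14,18-tetraen-1-yl]-1,4-dimethoxy-3-methylnaphthalene F4. F4 is then hydroxylated at its terminal E-methyl group with SeO2/t-BuOOH to give 15, at the cost of lower site selectivity in the oxidation.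

Step 10 (allylbarium coupling). The risks are the preparation of the activated barium, homocoupling to squalene, and incomplete alpha,alpha′ selectivity. The fallback is a sulfone (Biellmann-type) alkylation that sets out from 16 and 17 and comes back at 19. Chloride 17 and NaSO2Ph in DMF give (2E,6E)-farnesyl phenyl sulfone F5. n-BuLi in THF/DMPU at −78 °C gives [(2E,6E)-3,7,11-trimethyl-1-(phenylsulfonyl)dodeca-2,6,10-trien-1-yl]lithium F6. F6 is alkylated by 16 to give 1,4-dimethoxy-2-methyl-3-[(2E,7R,10E,14E,18E,22E,26E)-3,7,11,15,19,23,27,31-octamethyl-21-(phenylsulfonyl)dotriaconta-2,10,14,18,22,26,30-heptaen-1-yl]naphthalene F7 (either configuration at C21′). Reductive desulfonylation of F7 with Pd(dppp)Cl2 (cat.) and LiBHEt3 in THF at 0 °C gives 19.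

**Further compounds**
F1 | step 5 | (2E,6E)-8-(1,4-dimethoxy-3-methylnaphthalen-2-yl)-2,6-dimethylocta-2,6-dienal | O=C/C(C)=C/CC/C(C)=C/Cc1c(C)c(OC)c2ccccc2c1OC
F2 | step 5 | (2E,6E)-8-(1,4-dimethoxy-3-methylnaphthalen-2-yl)-2,6-dimethylocta-2,6-dienoic acid | OC(=O)/C(C)=C/CC/C(C)=C/Cc1c(C)c(OC)c2ccccc2c1OC
F3 | step 5 | (2R,6E)-8-(1,4-dimethoxy-3-methylnaphthalen-2-yl)-2,6-dimethyloct-6-enoic acid | OC(=O)[C@H](C)CCC/C(C)=C/Cc1c(C)c(OC)c2ccccc2c1OC
F4 | step 8 | 2-[(2E,7R,10E,14E)-3,7,11,15,19-pentamethylicosa-2,10,14,18-tetraen-1-yl]-1,4-dimethoxy-3-methylnaphthalene | CC(C)=CCC/C(C)=C/CC/C(C)=C/CC[C@H](C)CCC/C(C)=C/Cc1c(C)c(OC)c2ccccc2c1OC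
F5 | step 10 | (2E,6E)-farnesyl phenyl sulfone, [(2E,6E)-3,7,11-trimethyldodeca-2,6,10-trien-1-yl]sulfonylbenzene | CC(C)=CCC/C(C)=C/CC/C(C)=C/CS(=O)(=O)c1ccccc1
F6 | step 10 | [(2E,6E)-3,7,11-trimethyl-1-(phenylsulfonyl)dodeca-2,6,10-trien-1-yl]lithium | CC(C)=CCC/C(C)=C/CC/C(C)=C/C([Li])S(=O)(=O)c1ccccc1
F7 | step 10 | 1,4-dimethoxy-2-methyl-3-[(2E,7R,10E,14E,18E,22E,26E)-3,7,11,15,19,23,27,31-octamethyl-21-(phenylsulfonyl)dotriaconta-2,10,14,18,22,26,30-heptaen-1-yl]naphthalene | CC(C)=CCC/C(C)=C/CC/C(C)=C/C(C/C(C)=C/CC/C(C)=C/CC/C(C)=C/CC[C@H](C)CCC/C(C)=C/Cc1c(C)c(OC)c2ccccc2c1OC)S(=O)(=O)c1ccccc1
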